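**Strategy.** The cycloheptenone unit C(=O)–C(CH3)=C(chain) of the hydroazulene is read as a masked 2-methyl-1,3-dione, and the molecule is cut between its chain-bearing alkene carbon and the ethylene linker (Stork–Danheiser union with an alkyllithium of the oxepane–cyclohexane half). The key step makes the seven-membered ring from the cyclopentanone ring of a cis-bicyclo[3.3.0]octanone: chloro(methyl)ketene [2+2] addition to its silyl enol ether and reductive retro-aldol opening insert the C(=O)–CH(CH3) unit between the old carbonyl carbon and its α-CH2 in one flask. The precursor is a gem-dimethyl diquinane silyl enol ether carrying the tertiary carbinol, made by Pauson–Khand cyclization of (R)-dehydrolinalool. Both halves start from one epoxygeraniol.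

Key step: step 8

Remark: geraniol (1), dimethyl (2-oxopropyl)phosphonate (14) and benzyloxyacetaldehyde (16) are taken as purchased, the L-fructose-derived epoxidation ketone is used as a purchased catalyst, and centers that are erased later (ring-fusion CH of 5, chloro/methyl carbon of 9 and 10, methyl-bearing carbon of 11, carbinol carbon of 25) are left unspecified.

Step 1
Reactants: 1 geraniol
Product: 2 (2R,3R)-2,3-epoxygeraniol
Conditions: Ti(OiPr)4 (cat.), D-(−)-diisopropyl tartrate (cat.), t-BuOOH, 4 Å molecular sieves, CH2Cl2, −20 °C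
Reagents that add atoms: tert-butyl hydroperoxide, CC(C)(C)OO
Why: Sharpless asymmetric epoxidation of the allylic alcohol; the D-tartrate complex should deliver oxygen to the face that gives the (2R,3R)-epoxide and leave the remote trisubstituted alkene untouched.

Step 2
Reactants: 2 (2R,3R)-2,3-epoxygeraniol
Product: 3 (2S,3R)-2-(chloromethyl)-3-methyl-3-(4-methylpent-3-en-1-yl)oxirane
Conditions: PPh3, CCl4, NaHCO3, reflux
Reagents that add atoms: tetrachloromethane, ClC(Cl)(Cl)Cl
Why: Appel chlorination of the primary alcohol under neutral conditions that the epoxide tolerates; no stereocenter is touched (the descriptor changes only by priority).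

Step 3
Reactants: 3 epoxy chloride
Product: 4 (R)-dehydrolinalool, (3R)-3,7-dimethyloct-6-en-1-yn-3-ol
Conditions: n-BuLi (3.2 equiv), THF, −40 °C to rt; aq. NH4Cl
Reagents that add atoms: none
Why: Base-induced double elimination of a 2,3-epoxy chloride (deprotonation next to chlorine, eliminative epoxide opening to a chlorovinyl alkoxide, dehydrochlorination) should give the terminal alkynyl carbinol; the C–O bond of the tertiary center is never broken, so it stays (R).

Step 4
Reactants: 4 (R)-dehydrolinalool
Product: 5 (4R)-4-hydroxy-1,1,4-trimethyl-4,5,6,6a-tetrahydropentalen-2(1H)-one (both C6a epimers)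
Conditions: Co2(CO)8 (10 mol%), tetramethylthiourea (60 mol%), CO (1 atm), benzene, 70 °C
Reagents that add atoms: carbon monoxide, [C-]#[O+]
Why: Intramolecular Pauson–Khand [2+2+1] cycloaddition of the 1,6-enyne, helped by the fully substituted carbinol carbon in the tether, should form the cyclopentenone with the gem-dimethyl carbon from the alkene terminus; the new ring-fusion CH may form as a mixture because step 5 erases it.

Step 5
Reactants: 5 conjugated bicyclic enone
Product: 6 (4R)-4-hydroxy-1,1,4-trimethyl-3,4,5,6-tetrahydropentalen-2(1H)-one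
Conditions: KOt-Bu (3 equiv), t-BuOH/THF, 0 °C; inverse quench into cold 10% aq. AcOH
Reagents that add atoms: none
Why: Deconjugation through the extended dienolate: the only enolizable hydrogen is the γ ring-fusion CH (the α′ carbon is quaternary), and kinetic α-protonation should give the β,γ-enone with the tetrasubstituted ring-fusion alkene, converging both epimers of 5.

Step 6
Reactants: 6 β,γ-unsaturated hydroxy ketone
Product: 7 (3aR,4R,6aR)-4-hydroxy-1,1,4-trimethylhexahydropentalen-2(1H)-one (cis-fused, OH cis to both ring-fusion hydrogens)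
Conditions: [Ir(cod)(PCy3)(py)]PF6 (10 mol%), H2 (3 atm), CH2Cl2, rt
Reagents that add atoms: none
Why: Hydroxyl-directed homogeneous hydrogenation: the allylic tertiary OH binds iridium and both hydrogens should add to the alkene face syn to it, setting the two ring-fusion centers cis to each other and cis to OH.

Step 7
Reactants: 7 hydroxy diquinanone
Product: 8 bis(trimethylsilyl) derivative of 7 (C2=C3 trimethylsilyl enol ether, C4 trimethylsilyl ether)
Conditions: TMSOTf (2.5 equiv), Et3N (3 equiv), CH2Cl2, 0 °C
Reagents that add atoms: trimethylsilyl trifluoromethanesulfonate, C[Si](C)(C)OS(=O)(=O)C(F)(F)F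
Why: Soft enolization and silylation; the enol ether can only form toward the CH2 because the other α-carbon is quaternary, and the tertiary alcohol is silylated in the same operation.

Step 8
Reactants: 8 bis(trimethylsilyl) derivative
Product: 11 (1R,3aR,8aR)-1-hydroxy-1,4,4,6-tetramethyloctahydroazulene-5,7-dione, via chlorocyclobutanone adduct 9 (not isolated), via dechlorinated cyclobutanone 10 (not isolated)
Conditions: CH3CHClCOCl (slow addition), Et3N, hexane, 25 to 50 °C; filter, concentrate; Zn, AcOH, i-PrOH/H2O, 0 °C to rt; then 1 M HCl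
Reagents that add atoms: 2-chloropropanoyl chloride, CC(Cl)C(Cl)=O
Why: Dehydrochlorination of the acid chloride gives chloro(methyl)ketene, whose central carbon is attacked by the nucleophilic CH of the silyl enol ether; the chloro enolate then closes onto the silyloxocarbenium carbon (stepwise [2+2], a 4-exo closure of the cyclobutanone on the convex face of the cis-bicyclooctane), as in the known cycloadditions of halogenated ketenes with silyl enol ethers. Zinc in acetic acid then removes chlorine through the zinc enolate, and desilylation of the β-silyloxy cyclobutanone triggers strain-driven retro-aldol cleavage of the bond shared by the four- and five-membered rings, so the cyclopentanone ring expands by the two ketene carbons to the cycloheptane-1,3-dione, the sequence known for turning 1-silyloxycyclopentene into cycloheptane-1,3-dione with dichloroketene. Regiochemistry is secured twice: the enol ether can only lie away from the quaternary CMe2 carbon, and ketene polarity places the new carbonyl on the former α-CH2 carbon and the methyl-bearing carbon between the two carbonyls. The cyclobutane stereocenters and the chloro/methyl center are erased by reduction and fragmentation, the methyl-bearing carbon of 11 is epimerizable and later becomes sp2, and the three existing stereocenters are not touched, so no stereoselectivity is required. The one demand is that four-ring closure next to the quaternary carbon outruns silyl transfer to open-chain C-acylation, which the nonpolar solvent and the α-chloro substituent should favor.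

Step 9
Reactants: 11 hydroxy dione
Product: 12 (1R,3aR,8aR)-1-hydroxy-7-methoxy-1,4,4,6-tetramethyl-2,3,3a,4,8,8a-hexahydroazulen-5(1H)-one
Conditions: HC(OMe)3, MeOH, camphorsulfonic acid (cat.), rt
Reagents that add atoms: trimethyl orthoformate, COC(OC)OC
Why: Acid-catalyzed vinylogous ester formation under thermodynamic control should place methoxy on the carbonyl carbon flanked by CH2 and keep the ketone next to the quaternary CMe2 carbon, the regiochemistry known for 4,4-dimethylcyclohexane-1,3-dione.

Step 10
Reactants: 2 (2R,3R)-2,3-epoxygeraniol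
Product: 13 (2S,3R)-2-(iodomethyl)-3-methyl-3-(4-methylpent-3-en-1-yl)oxirane
Conditions: I2, PPh3, imidazole, CH2Cl2, 0 °C
Reagents that add atoms: iodine, II
Why: Appel-type iodination of the primary epoxy alcohol; stereocenters are untouched.

Step 11
Reactants: 13 epoxy iodide; 14 dimethyl (2-oxopropyl)phosphonate
Product: 15 dimethyl {4-[(2R,3R)-3-methyl-3-(4-methylpent-3-en-1-yl)oxiran-2-yl]-2-oxobutyl}phosphonate
Conditions: 14, NaH then n-BuLi, THF, 0 °C; add 13, 0 °C to rt; aq. NH4Cl
Reagents that add atoms: none
Why: γ-Alkylation of the β-ketophosphonate dianion by SN2 at the primary iodide; displacement at CH2I should be faster than opening of the trisubstituted oxirane.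

Step 12
Reactants: 15 β-ketophosphonate; 16 benzyloxyacetaldehyde
Product: 17 (E)-6-(benzyloxy)-1-[(2R,3R)-3-methyl-3-(4-methylpent-3-en-1-yl)oxiran-2-yl]hex-4-en-3-one
Conditions: LiCl, i-Pr2NEt, MeCN, rt
Reagents that add atoms: none
Why: Horner–Wadsworth–Emmons olefination under mild LiCl/amine conditions should give the (E)-enone without touching the epoxide.

Step 13
Reactants: 17 epoxy enone
Product: 18 (E)-6-(benzyloxy)-1-[(2R,3R)-3-{2-[(2S)-3,3-dimethyloxiran-2-yl]ethyl}-3-methyloxiran-2-yl]hex-4-en-3-one
Conditions: L-fructose-derived Shi ketone (30 mol%), Oxone (2KHSO5·KHSO4·K2SO4), K2CO3, Bu4NHSO4, MeCN/dimethoxymethane/aq. buffer pH 10.5, 0 °C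
Reagents that add atoms: potassium peroxymonosulfate, [K+].[O-]S(=O)(=O)OO
Why: Shi epoxidation: the chiral dioxirane should epoxidize the electron-rich trisubstituted alkene through a spiro transition state with catalyst control to the (S)-epoxide, while the electron-poor enone alkene does not react.

Step 14
Reactants: 18 diepoxy enone
Product: 19 (Z)-triethylsilyl enol ether of the saturated ketone (silyloxy carbon C3 of the hexene chain, alkene toward the benzyloxyethyl end)
Conditions: Et3SiH, RhCl(PPh3)3 (2 mol%), toluene, 50 °C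
Reagents that add atoms: triethylsilane, CC[SiH](CC)CC
Why: Rhodium-catalyzed 1,4-hydrosilylation of the enone through its s-cis conformer should give regiospecifically the (Z)-silyl enol ether on the side of the former alkene, which direct enolization of the saturated ketone could not do.

Step 15
Reactants: 19 diepoxy (Z)-enol silane
Product: 20 (3S,5aR,6R,9aR)-6-[2-(benzyloxy)ethyl]-2,2,5a-trimethyl-3-(triethylsilyloxy)octahydro-1-benzoxepin-7(2H)-one
Conditions: TESOTf (1.2 equiv), 2,6-di-tert-butyl-4-methylpyridine, CH2Cl2, −78 °C; aq. NaHCO3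
Reagents that add atoms: triethylsilyl trifluoromethanesulfonate, CC[Si](CC)(CC)OS(=O)(=O)C(F)(F)F
Why: Silyl triflate-promoted tandem oxa-/carbacyclization of a diepoxide: the silylated terminal epoxide is opened at its tertiary carbon by the oxygen of the second epoxide to a bicyclic epoxonium ion, which the enol silane opens at the tertiary carbon with inversion through a chair, so the trans ring fusion follows from the trans-epoxide, the oxepane carbinol center is carried over from the (S)-epoxide, and the (Z)-enol ether puts the side chain equatorial.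

Step 16
Reactants: 20 bicyclic ketone
Product: 21 (3S,5aR,6R,7S,9aR)-6-[2-(benzyloxy)ethyl]-2,2,5a,7-tetramethyl-3-(triethylsilyloxy)decahydro-1-benzoxepin-7-ol
Conditions: MeLi, CeCl3, THF, −78 °C; aq. NH4Cl
Reagents that add atoms: methyllithium, [Li]C
Why: 1,2-Addition of the organocerium reagent: axial attack is blocked by the syn-axial angular methyl group, so methyl should enter equatorially and give the axial tertiary alcohol (7S), while CeCl3 suppresses enolization of the epimerizable α-center.

Step 17
Reactants: 21 benzyl ether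
Product: 22 (3S,5aR,6R,7S,9aR)-6-(2-hydroxyethyl)-2,2,5a,7-tetramethyl-3-(triethylsilyloxy)decahydro-1-benzoxepin-7-ol
Conditions: H2 (1 atm), Pd/C (10% palladium on carbon), EtOAc, rt
Reagents that add atoms: none
Why: Hydrogenolysis of the benzyl ether in ethyl acetate, conditions under which the triethylsilyl ether and the other C–O bonds should survive.

Step 18
Reactants: 22 diol
Product: 23 (3S,5aR,6R,7S,9aR)-6-(2-iodoethyl)-2,2,5a,7-tetramethyl-3-(triethylsilyloxy)decahydro-1-benzoxepin-7-ol
Conditions: I2, PPh3, imidazole, CH2Cl2, 0 °C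
Reagents that add atoms: iodine, II
Why: Appel-type iodination selective for the primary alcohol; the hindered axial tertiary alcohol should not react.

Step 19
Reactants: 23 iodide; 12 vinylogous ester
Product: 26 target CNP0397160.2, via alkyllithium alkoxide 24 (not isolated), via tertiary carbinol adduct 25 (not isolated)
Conditions: 23: MeLi (1 equiv) then t-BuLi (2.1 equiv), Et2O/pentane, −78 °C; add 12 (pre-treated with MeLi, 1 equiv, THF, −78 °C); −78 to 0 °C; then 1 M HCl, THF, rt
Reagents that add atoms: water, O
Why: Iodine–lithium exchange after deprotonation of the free hydroxyl, then the Stork–Danheiser sequence: 1,2-addition of the primary alkyllithium to the vinylogous ester carbonyl and acid-induced ionization and hydrolysis transpose the carbonyl to the 2-methyl-3-alkyl enone, and the same acid removes the triethylsilyl ether; no stereocenter is formed or touched.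

**Compound list**

1 | geraniol | CC(C)=CCC/C(C)=C/CO | starting material
2 | (2R,3R)-2,3-epoxygeraniol | CC(C)=CCC[C@@]1(C)O[C@@H]1CO | intermediate
3 | (2S,3R)-2-(chloromethyl)-3-methyl-3-(4-methylpent-3-en-1-yl)oxirane | CC(C)=CCC[C@@]1(C)O[C@@H]1CCl | intermediate
4 | (R)-dehydrolinalool | C#C[C@](C)(O)CCC=C(C)C | intermediate
5 | (4R)-4-hydroxy-1,1,4-trimethyl-4,5,6,6a-tetrahydropentalen-2(1H)-one, C6a epimers | CC1(C)C(=O)C=C2C1CC[C@@]2(C)O | intermediate
6 | (4R)-4-hydroxy-1,1,4-trimethyl-3,4,5,6-tetrahydropentalen-2(1H)-one | CC1(C)C(=O)CC2=C1CC[C@@]2(C)O | intermediate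
7 | (3aR,4R,6aR)-4-hydroxy-1,1,4-trimethylhexahydropentalen-2(1H)-one | O=C1C(C)(C)[C@@H]2CC[C@@](C)(O)[C@@H]2C1 | intermediate
8 | bis(trimethylsilyl) derivative of 7 (enol ether and tertiary ether) | CC1(C)C(O[Si](C)(C)C)=C[C@H]2[C@](C)(O[Si](C)(C)C)CC[C@@H]12 | intermediate
9 | tricyclic 2-chloro-2-methylcyclobutanone [2+2] adduct of 8 | CC1(C)[C@@H]2CC[C@@](C)(O[Si](C)(C)C)[C@@H]2[C@H]3C(=O)C(C)(Cl)[C@@]13O[Si](C)(C)C | intermediate (not isolated)
10 | dechlorinated 2-methylcyclobutanone | CC1(C)[C@@H]2CC[C@@](C)(O[Si](C)(C)C)[C@@H]2[C@H]3C(=O)C(C)[C@@]13O[Si](C)(C)C | intermediate (not isolated)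
11 | (1R,3aR,8aR)-1-hydroxy-1,4,4,6-tetramethyloctahydroazulene-5,7-dione, C6 epimers | CC1C(=O)C(C)(C)[C@@H]2CC[C@@](C)(O)[C@@H]2CC1=O | intermediate
12 | (1R,3aR,8aR)-1-hydroxy-7-methoxy-1,4,4,6-tetramethyl-2,3,3a,4,8,8a-hexahydroazulen-5(1H)-one | COC1=C(C)C(=O)C(C)(C)[C@@H]2CC[C@@](C)(O)[C@@H]2C1 | intermediate
13 | (2S,3R)-2-(iodomethyl)-3-methyl-3-(4-methylpent-3-en-1-yl)oxirane | CC(C)=CCC[C@@]1(C)O[C@@H]1CI | intermediate
14 | dimethyl (2-oxopropyl)phosphonate | CC(=O)CP(=O)(OC)OC | starting material
15 | dimethyl {4-[(2R,3R)-3-methyl-3-(4-methylpent-3-en-1-yl)oxiran-2-yl]-2-oxobutyl}phosphonate | CC(C)=CCC[C@@]1(C)O[C@@H]1CCC(=O)CP(=O)(OC)OC | intermediate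
16 | benzyloxyacetaldehyde | O=CCOCc1ccccc1 | starting material
17 | (E)-6-(benzyloxy)-1-[(2R,3R)-3-methyl-3-(4-methylpent-3-en-1-yl)oxiran-2-yl]hex-4-en-3-one | CC(C)=CCC[C@@]1(C)O[C@@H]1CCC(=O)/C=C/COCc1ccccc1 | intermediate
18 | (E)-6-(benzyloxy)-1-[(2R,3R)-3-{2-[(2S)-3,3-dimethyloxiran-2-yl]ethyl}-3-methyloxiran-2-yl]hex-4-en-3-one | CC1(C)O[C@H]1CC[C@@]2(C)O[C@@H]2CCC(=O)/C=C/COCc3ccccc3 | intermediate
19 | (Z)-triethylsilyl enol ether of the diepoxy ketone | CC1(C)O[C@H]1CC[C@@]2(C)O[C@@H]2CC/C(O[Si](CC)(CC)CC)=C/CCOCc3ccccc3 | intermediate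
20 | (3S,5aR,6R,9aR)-6-[2-(benzyloxy)ethyl]-2,2,5a-trimethyl-3-(triethylsilyloxy)octahydro-1-benzoxepin-7(2H)-one | c1ccccc1COCC[C@@H]2[C@@]3(C)CC[C@H](O[Si](CC)(CC)CC)C(C)(C)O[C@@H]3CCC2=O | intermediate
21 | (3S,5aR,6R,7S,9aR)-6-[2-(benzyloxy)ethyl]-2,2,5a,7-tetramethyl-3-(triethylsilyloxy)decahydro-1-benzoxepin-7-ol | c1ccccc1COCC[C@@H]2[C@@]3(C)CC[C@H](O[Si](CC)(CC)CC)C(C)(C)O[C@@H]3CC[C@]2(C)O | intermediate
22 | (3S,5aR,6R,7S,9aR)-6-(2-hydroxyethyl)-2,2,5a,7-tetramethyl-3-(triethylsilyloxy)decahydro-1-benzoxepin-7-ol | OCC[C@@H]1[C@@]2(C)CC[C@H](O[Si](CC)(CC)CC)C(C)(C)O[C@@H]2CC[C@]1(C)O | intermediate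
23 | (3S,5aR,6R,7S,9aR)-6-(2-iodoethyl)-2,2,5a,7-tetramethyl-3-(triethylsilyloxy)decahydro-1-benzoxepin-7-ol | ICC[C@@H]1[C@@]2(C)CC[C@H](O[Si](CC)(CC)CC)C(C)(C)O[C@@H]2CC[C@]1(C)O | intermediate
24 | alkyllithium lithium alkoxide from 23 | [Li]CC[C@@H]1[C@@]2(C)CC[C@H](O[Si](CC)(CC)CC)C(C)(C)O[C@@H]2CC[C@]1(C)O[Li] | intermediate (not isolated)
25 | tertiary carbinol 1,2-adduct (shown protonated) | COC1=C(C)C(O)(CC[C@@H]2[C@@]3(C)CC[C@H](O[Si](CC)(CC)CC)C(C)(C)O[C@@H]3CC[C@]2(C)O)C(C)(C)[C@@H]2CC[C@@](C)(O)[C@@H]2C1 | intermediate (not isolated)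
26 | CNP0397160.2 | CC1=C(CC[C@@H]2[C@@]3(C)CC[C@H](O)C(C)(C)O[C@@H]3CC[C@]2(C)O)C(C)(C)[C@@H]2CC[C@@](C)(O)[C@@H]2CC1=O | target

**Count.** Total steps: 19. Longest linear sequence: 11 steps (steps 1, 10 to 18, 19); the other branch (steps 1 to 9, 19) has 10.

**Steps most likely to fail**

Step 8. The alkyl chloroketene may add too slowly to the hindered enol ether, or the zwitterion may collapse by silyl transfer to open-chain C-acylation instead of closing the four-membered ring next to the quaternary carbon. Fallback, setting out from 8: the far more electrophilic dichloroketene (Cl2CHCOCl, Et3N, hexane) should give the dichlorocyclobutanone adduct F1. Zn/AcOH then dechlorinates and fragments it to the unmethylated dione (1R,3aR,8aR)-1-hydroxy-1,4,4-trimethyloctahydroazulene-5,7-dione F2. C-methylation between the carbonyls (MeI, K2CO3, acetone) comes back to the route at 11.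

Step 15. The silyl triflate may desilylate the enol silane before C–C bond formation, or the enol silane may attack an epoxide directly, so that the cascade stops at ketone or monocyclic material. Fallback, setting out from 19: CsF and PhNTf2 convert the enol silane with retention of geometry into the (Z)-enol triflate F3. Kumada coupling with Me3SiCH2MgCl and Pd(PPh3)4 gives the allylsilane F4, a terminator that is inert to silyl triflate. The same TESOTf cascade then ends by loss of the trimethylsilyl group and gives the exocyclic methylene bicycle F5. Ozonolysis (O3, CH2Cl2, −78 °C; Me2S) comes back to the route at 20.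

Step 4. Insertion of the trisubstituted gem-dimethyl alkene into the cobalt–alkyne complex may be too slow, so that the complex decomposes or the alkyne oligomerizes. Fallback, setting out from 4: selective ozonolysis of the alkene (O3, −78 °C; Me2S) gives the lactol (5R)-5-ethynyl-5-methyltetrahydrofuran-2-ol F6. Wittig methylenation (Ph3P=CH2, excess) gives (R)-3-methylhept-6-en-1-yn-3-ol F7. Its Pauson–Khand reaction with the unhindered monosubstituted alkene gives (4R)-4-hydroxy-4-methyl-4,5,6,6a-tetrahydropentalen-2(1H)-one F8. Two rounds of α′-methylation at the CH2 next to the carbonyl (excess LDA, MeI, THF, −78 °C) come back to the route at 5.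

**Further compounds**

F1 | step 8 | tricyclic 2,2-dichlorocyclobutanone [2+2] adduct of 8 | CC1(C)[C@@H]2CC[C@@](C)(O[Si](C)(C)C)[C@@H]2[C@H]3C(=O)C(Cl)(Cl)[C@@]13O[Si](C)(C)C
F2 | step 8 | (1R,3aR,8aR)-1-hydroxy-1,4,4-trimethyloctahydroazulene-5,7-dione | O=C1CC(=O)C(C)(C)[C@@H]2CC[C@@](C)(O)[C@@H]2C1
F3 | step 15 | (Z)-enol triflate of the diepoxy ketone | CC1(C)O[C@H]1CC[C@@]2(C)O[C@@H]2CC/C(OS(=O)(=O)C(F)(F)F)=C/CCOCc3ccccc3
F4 | step 15 | diepoxy allylsilane | CC1(C)O[C@H]1CC[C@@]2(C)O[C@@H]2CC/C(C[Si](C)(C)C)=C/CCOCc3ccccc3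
F5 | step 15 | (3S,5aR,6S,9aR)-6-[2-(benzyloxy)ethyl]-2,2,5a-trimethyl-7-methylidene-3-(triethylsilyloxy)decahydro-1-benzoxepine | c1ccccc1COCC[C@@H]2[C@@]3(C)CC[C@H](O[Si](CC)(CC)CC)C(C)(C)O[C@@H]3CCC2=C
F6 | step 4 | (5R)-5-ethynyl-5-methyltetrahydrofuran-2-ol | C#C[C@@]1(C)CCC(O)O1
F7 | step 4 | (R)-3-methylhept-6-en-1-yn-3-ol | C#C[C@](C)(O)CCC=C
F8 | step 4 | (4R)-4-hydroxy-4-methyl-4,5,6,6a-tetrahydropentalen-2(1H)-one | O=C1CC2CC[C@@](C)(O)C2=C1
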